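**Retrosynthetic overview**
1. Carotane numbering. Ring A is C1 (quaternary CMe), C2, C3, C4 (carbinol) and C5 (fusion CH). Ring B is C1, C5, C6 (ester carbon), C7, C8 (CMe), C9 and C10 (C=O).
2. Ring B is opened at C6–C7 together with the C6O–acyl bond, and C8=C9 is moved back to C7=C8. This leads to a monocyclic ring A keto aldehyde plus 3,4,5-trimethoxybenzoyl chloride (aroyloxycarbenium Prins–ene closure).
3. Enabling feature: in ring B, C6 (acyloxy) and C10 (ketone) stand 1,5 across C7–C8(Me)=C9, and C10 is flanked by quaternary C1. The ester can therefore activate C6, the C7=C8 methallyl alkene is the only nucleophile, and the proton lost at the end sits on C9.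
4. The methallyl ketone arm comes from an acetyl group (C8–C9 by enolate alkenylation). The acetyl group comes from an isopropenyl group (ozonolysis).
5. Ring A is bought as 3-methylcyclopent-2-enone. C1 is set by asymmetric conjugate addition, C5–C6 by trapping that enolate, and C4 by isopropyl addition. Ring order: A is present from the start, B is closed last.

Key step: step 7

Assumption: in step 1 the antipode of the carbene precursor is taken that delivers isopropenyl to the enone face giving (S)-C1; if the sense proves opposite, the other antipode is used.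
Convention: the β face is the face of ring A that carries the C1 methyl group.

**Step 1**
Reactants: 1 3-methylcyclopent-2-en-1-one; 2 isopropenylmagnesium bromide
Product: 4 trimethyl{[(3S)-3-methyl-3-(prop-1-en-2-yl)cyclopent-1-en-1-yl]oxy}silane, via bromomagnesium enolate 3 (not isolated)
Conditions: Cu(OTf)2 (3 mol %), tert-leucinol-derived 1-mesityl-3-(1-hydroxy-3,3-dimethylbutan-2-yl)imidazolinium hexafluorophosphate (4 mol %), Et2O, −30 °C; then TMSCl, Et3N, DMPU, −30 → 20 °C
Reagents that add atoms: isopropenylmagnesium bromide, CC(=C)[Mg]Br; chlorotrimethylsilane, C[Si](C)(C)Cl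
Why: Copper/N-heterocyclic-carbene-catalysed asymmetric conjugate addition of a Grignard reagent to a β-substituted cyclic enone is a known route to all-carbon quaternary centres; the chiral alkoxy-carbene copper complex selects the enone face and should set C1 as (S), and silylation of the regiodefined enolate fixes the enol double bond toward C5.

**Step 2**
Reactants: 4 enol silane; 5 trimethyl orthoformate
Product: 6 (2S,3S)-2-(dimethoxymethyl)-3-methyl-3-(prop-1-en-2-yl)cyclopentan-1-one
Conditions: HC(OMe)3, BF3·OEt2, CH2Cl2, −78 °C
Reagents that add atoms: trimethyl orthoformate, COC(OC)OC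
Why: In this Mukaiyama-type addition of an enol silane to a BF3-activated orthoformate, the electrophile should approach C5 anti to the larger isopropenyl group on C1, and the epimerisable C5 prefers the same trans arrangement, so C6 ends cis to the C1 methyl group (β).

**Step 3**
Reactants: 6 keto acetal; 7 isopropylmagnesium chloride
Product: 8 (1R,2R,3S)-2-(dimethoxymethyl)-3-methyl-3-(prop-1-en-2-yl)-1-(propan-2-yl)cyclopentan-1-ol
Conditions: i-PrMgCl, LaCl3·2LiCl (1 equiv), THF, 0 °C; aq NH4Cl
Reagents that add atoms: isopropylmagnesium chloride, CC(C)[Mg]Cl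
Why: Grignard 1,2-addition moderated by LaCl3·2LiCl is a known remedy for enolisation and hydride transfer with hindered cyclopentanones; attack anti to the β-oriented C5 dimethoxymethyl group and the β C1 methyl should place isopropyl on the α face and the C4 hydroxyl cis to C6.

**Step 4**
Reactants: 8 tertiary alcohol
Product: 9 1-[(1S,2R,3R)-2-(dimethoxymethyl)-3-hydroxy-1-methyl-3-(propan-2-yl)cyclopentyl]ethan-1-one
Conditions: O3, CH2Cl2–MeOH, −78 °C; then Me2S, −78 → 20 °C
Reagents that add atoms: ozone, [O-][O+]=O
Why: Ozonolysis with reductive work-up cleaves the only alkene, turns the isopropenyl group into the C10 acetyl group (its methyl is C9) and touches no stereocentre.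

**Step 5**
Reactants: 9 methyl ketone; 10 2-bromopropene
Product: 12 1-[(1S,2R,3R)-2-(dimethoxymethyl)-3-hydroxy-1-methyl-3-(propan-2-yl)cyclopentyl]-3-methylbut-3-en-1-one, via dilithium alkoxide dienolate 11 (not isolated)
Conditions: LiHMDS (3.2 equiv), Pd2(dba)3 (2.5 mol %), 2-dicyclohexylphosphino-2'-(dimethylamino)biphenyl (6 mol %), THF, 20 → 45 °C; then AcOH, THF, −78 °C
Reagents that add atoms: 2-bromopropene, CC(Br)=C
Why: In this palladium-catalysed α-alkenylation of a ketone enolate with a vinyl bromide, only C9 can enolise because C1 is quaternary, the coupled product rests as its dienolate, and kinetic α-protonation in the cold should return the β,γ-unsaturated (methallyl) ketone.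

**Step 6**
Reactants: 12 methallyl ketone acetal
Product: 13 (1R,2R,5S)-2-hydroxy-5-methyl-5-(3-methylbut-3-enoyl)-2-(propan-2-yl)cyclopentane-1-carbaldehyde
Conditions: PPTS (20 mol %), acetone–H2O, 35 °C; used without storage
Reagents that add atoms: water, O
Why: Mild acid hydrolysis of the dimethyl acetal frees the C6 aldehyde, and C5 keeps (and, being epimerisable, prefers) the arrangement with the formyl group trans to both the acyl arm and the isopropyl group.

**Step 7**
Reactants: 13 keto aldehyde; 14 3,4,5-trimethoxybenzoyl chloride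
Product: 16 [(3R,3aS,4S,8aS)-3-hydroxy-6,8a-dimethyl-8-oxo-3-(propan-2-yl)-1,2,3,3a,4,5,8,8a-octahydroazulen-4-yl] 3,4,5-trimethoxybenzoate, via alpha-chloroalkyl aroate 15 (not isolated)
Conditions: 14 (1.05 equiv), ZnCl2 (10 mol %), CH2Cl2, 0 °C; then 2,6-di-tert-butyl-4-methylpyridine, AgOTf (1.2 equiv), −60 → −20 °C
Reagents that add atoms: 3,4,5-trimethoxybenzoyl chloride, COc1cc(C(=O)Cl)cc(OC)c1OC
Why: Proposed new method: ZnCl2 should add the aroyl chloride across the C6 formyl group to give the α-chloroalkyl aroate, AgOTf ionises it to an aroyloxycarbenium ion, the terminal alkene carbon C7 attacks C6, and the tertiary C8 cation gives up a C9 proton to the hindered pyridine, which leaves the conjugated C8=C9–C10 enone and the finished ester in one operation. The closest known reaction types are the Lewis-acid type-two intramolecular carbonyl-ene (Prins) cyclisation of 6-methylhept-6-enals to seven-membered rings and the Hosomi–Sakurai and Mukaiyama additions to acylals and α-acyloxy ethers, which pass through the same kind of cation; what is new is their combination, with an aroyl chloride as activator, in a carbocycle-forming alkene closure. Ring B closes 7-endo-trig (both alkene carbons end in the ring, Markovnikov charge on C8), whereas 6-exo closure through C8 would need a primary cation and aldol closure through C9 would be a 5-(enolendo) process leading to a trans-fused bicyclo[3.3.0]octane. C6, the only new stereocentre, is controlled by ring A: C7 must approach between H5 and C1, anti to the fully substituted C4, and the bulky aroyloxy group then takes the open pseudo-equatorial sector anti to C1, which places H6 anti to H5, that is (6S), while C1, C4 and C5 are untouched and the trans ring fusion is already written into the trans C6/C10 arms. The step needs acylation at the aldehyde oxygen rather than at the C4 hydroxyl, and proton loss from C9 rather than from C7 or the methyl group; the first is secured by the hindered tertiary C4–OH and by consuming the acid chloride before silver is added, the second by the acidity of C9–H next to C10 and by conjugation in the product.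

**Compound list**
1 | 3-methylcyclopent-2-en-1-one | CC1=CC(=O)CC1 | starting material
2 | isopropenylmagnesium bromide | CC(=C)[Mg]Br | starting material
3 | bromomagnesium (3S)-3-methyl-3-(prop-1-en-2-yl)cyclopent-1-en-1-olate | CC(=C)[C@@]1(C)CCC(O[Mg]Br)=C1 | intermediate
4 | trimethyl{[(3S)-3-methyl-3-(prop-1-en-2-yl)cyclopent-1-en-1-yl]oxy}silane | CC(=C)[C@@]1(C)CCC(O[Si](C)(C)C)=C1 | intermediate
5 | trimethyl orthoformate | COC(OC)OC | starting material
6 | (2S,3S)-2-(dimethoxymethyl)-3-methyl-3-(prop-1-en-2-yl)cyclopentan-1-one | CC(=C)[C@@]1(C)CCC(=O)[C@@H]1C(OC)OC | intermediate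
7 | isopropylmagnesium chloride | CC(C)[Mg]Cl | starting material
8 | (1R,2R,3S)-2-(dimethoxymethyl)-3-methyl-3-(prop-1-en-2-yl)-1-(propan-2-yl)cyclopentan-1-ol | CC(=C)[C@@]1(C)CC[C@@](O)(C(C)C)[C@@H]1C(OC)OC | intermediate
9 | 1-[(1S,2R,3R)-2-(dimethoxymethyl)-3-hydroxy-1-methyl-3-(propan-2-yl)cyclopentyl]ethan-1-one | CC(=O)[C@@]1(C)CC[C@@](O)(C(C)C)[C@@H]1C(OC)OC | intermediate
10 | 2-bromopropene | CC(Br)=C | starting material
11 | dilithium salt (C4 alkoxide, C10 dienolate) of 12 | [Li]OC(=CC(C)=C)[C@@]1(C)CC[C@@](O[Li])(C(C)C)[C@@H]1C(OC)OC | intermediate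
12 | 1-[(1S,2R,3R)-2-(dimethoxymethyl)-3-hydroxy-1-methyl-3-(propan-2-yl)cyclopentyl]-3-methylbut-3-en-1-one | CC(=C)CC(=O)[C@@]1(C)CC[C@@](O)(C(C)C)[C@@H]1C(OC)OC | intermediate
13 | (1R,2R,5S)-2-hydroxy-5-methyl-5-(3-methylbut-3-enoyl)-2-(propan-2-yl)cyclopentane-1-carbaldehyde | CC(=C)CC(=O)[C@@]1(C)CC[C@@](O)(C(C)C)[C@@H]1C=O | intermediate
14 | 3,4,5-trimethoxybenzoyl chloride | COc1cc(C(=O)Cl)cc(OC)c1OC | starting material
15 | chloro[(1R,2R,5S)-2-hydroxy-5-methyl-5-(3-methylbut-3-enoyl)-2-(propan-2-yl)cyclopentyl]methyl 3,4,5-trimethoxybenzoate (both configurations at the chloro carbon) | CC(=C)CC(=O)[C@@]1(C)CC[C@@](O)(C(C)C)[C@@H]1C(Cl)OC(=O)c1cc(OC)c(OC)c(OC)c1 | intermediate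
16 | CNP0218356.1, [(3R,3aS,4S,8aS)-3-hydroxy-6,8a-dimethyl-8-oxo-3-(propan-2-yl)-1,2,3,3a,4,5,8,8a-octahydroazulen-4-yl] 3,4,5-trimethoxybenzoate | COc1cc(C(=O)O[C@H]2CC(C)=CC(=O)[C@@]3(C)CC[C@@](O)(C(C)C)[C@H]23)cc(OC)c1OC | target

Total step count: 7. Longest linear sequence: 7 steps (from 1).

**Steps most likely to fail**

Step 7. Three things may go wrong:
- The C7=C8 double bond may migrate into conjugation before C6 is attacked.
- The aroyl group may transfer from the chloro ester to the C4 hydroxyl.
- Facial selectivity at C6 may be poor.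

Step 1. Face selection may be weak with the five-membered enone, 1,2-addition may compete, or silylation of the enolate may be incomplete. The fallback sets out from 1 and comes back at 6. It builds the isopropenyl group in two stages from a nucleophile whose scope covers β-substituted cyclopentenones.
- Trimethylsilylacetylene is hydroaluminated with i-Bu2AlH to diisobutyl[1-(trimethylsilyl)ethenyl]aluminium F1.
- N-heterocyclic-carbene–copper-catalysed conjugate addition of this alane to 1 gives the diisobutylaluminium enolate F2.
- TMSOTf converts it into the bis-silyl enol silane F3.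
- Orthoformate 5 with BF3·OEt2 gives the silylvinyl keto acetal F4, where the larger group on C1 should also sharpen the C5 selectivity.
- Iododesilylation with N-iodosuccinimide gives the iodovinyl keto acetal F5.
- Negishi coupling with Me2Zn and Pd(PPh3)4 turns F5 into 6.

Step 5. Alkenylation may occur twice, the hindered enolate may couple sluggishly, or base may shift the new alkene into conjugation. The fallback sets out from 9 and comes back at 12, and it forms C9–C10 instead of C8–C9. Haloform cleavage of the methyl ketone (NaOCl, NaOH) gives the cyclopentanecarboxylic acid F6. This is converted (1,1'-carbonyldiimidazole, MeNH(OMe)·HCl) into the Weinreb amide F7. Methallylmagnesium chloride (excess, THF, −78 °C, cold NH4Cl quench) then gives 12.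

**Further compounds**
F1 | step 1 | diisobutyl[1-(trimethylsilyl)ethenyl]aluminium | C=C([Si](C)(C)C)[Al](CC(C)C)CC(C)C
F2 | step 1 | diisobutylaluminium (3S)-3-methyl-3-[1-(trimethylsilyl)ethenyl]cyclopent-1-en-1-olate | C=C([Si](C)(C)C)[C@@]1(C)CCC(O[Al](CC(C)C)CC(C)C)=C1
F3 | step 1 | trimethyl({(3S)-3-methyl-3-[1-(trimethylsilyl)ethenyl]cyclopent-1-en-1-yl}oxy)silane | C=C([Si](C)(C)C)[C@@]1(C)CCC(O[Si](C)(C)C)=C1
F4 | step 1 | (2S,3S)-2-(dimethoxymethyl)-3-methyl-3-[1-(trimethylsilyl)ethenyl]cyclopentan-1-one | C=C([Si](C)(C)C)[C@@]1(C)CCC(=O)[C@@H]1C(OC)OC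
F5 | step 1 | (2S,3S)-2-(dimethoxymethyl)-3-(1-iodoethenyl)-3-methylcyclopentan-1-one | C=C(I)[C@@]1(C)CCC(=O)[C@@H]1C(OC)OC
F6 | step 5 | (1S,2R,3R)-2-(dimethoxymethyl)-3-hydroxy-1-methyl-3-(propan-2-yl)cyclopentane-1-carboxylic acid | OC(=O)[C@@]1(C)CC[C@@](O)(C(C)C)[C@@H]1C(OC)OC
F7 | step 5 | (1S,2R,3R)-2-(dimethoxymethyl)-3-hydroxy-N-methoxy-N,1-dimethyl-3-(propan-2-yl)cyclopentane-1-carboxamide | CON(C)C(=O)[C@@]1(C)CC[C@@](O)(C(C)C)[C@@H]1C(OC)OC
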